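## Structural features

The target is a single carbocycle, a cyclohex-2-enone in which every ring atom is substituted. The ring is numbered C1 (alkene carbon carrying the C7 hydroxymethyl group), C2 (ketone), C3 (oxygen acylated by (E)-4-hydroxy-2-methylbut-2-enoic acid), C4 (isopropyl), C5 (isobutyrate) and C6 (alkene CH); the contiguous stereocentres C3, C4 and C5 are R, S and S. The C3 oxygen is trans and the C5 oxygen cis to the isopropyl group, so the two acyloxy groups are trans to each other. The skeleton has no ring fusion and no quaternary carbon; the difficulty is to set three adjacent centres around a C-branched carbon in one absolute sense and to tell four oxygens apart (O3 and O5 carry different acyl groups, O7 and the side-chain oxygen stay free). Fragile points are the C3 ester α to the ketone (epimerisable C3–H), the allylic C5 ester (its loss leads towards a phenol), two free primary allylic alcohols and the E trisubstituted side-chain alkene, so strong base, strong acid and late redox changes are excluded. The C2 carbonyl and the C5 oxygen stand 1,4 across the C1=C6 alkene, which is the pattern of a 7-oxanorbornene from a 2-oxyfuran after its oxygen bridge has opened. O7, C7, C1, C2 and C3 form a five-atom chain, so one boron atom between O7 and C3 closes a six-membered ring; the key step uses this link to tie an alkenylboron dienophile to the furan, which fixes regiochemistry and the endo position of boron and so the C3–C5 relative configuration.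

## Logic of the disconnections

**20 to 19.** No skeletal bond is cut; the O–Si bonds at O7 and at the side-chain oxygen are restored. The two primary hydroxyls are the most nucleophilic oxygens and must be silent while O3 and O5 are acylated; two silyl ethers of the same kind allow one closing operation. The forward step must remove silicon without moving an acyl group or epimerising C3.

**19 to 18.** The O5–C(acyl) bond of the isobutyrate is cut. O5 is the oxygen that is unveiled last, so its acylation is the last skeletal operation and needs no selectivity. The demand is a mild acylation next to the cis isopropyl group that does not enolise the α-acyloxy ketone.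

**18 to 17.** O5 is reconnected to C2, turning the hydroxy enone into a bridgehead silyl ketal of a 7-oxanorbornene. This keeps O5 masked while O3 is acylated and exposes the [4+2] retron. The forward step is a ketal hydrolysis that must be faster than acid cleavage of the two primary silyl ethers and must not break the C5–O bond.

**17 to 12 and 16.** The O3–C(acyl) ester bond is cut, which makes the route convergent. The demand is acylation of a hindered endo secondary hydroxyl by an α-branched unsaturated acid under basic conditions that leave the silyl ketal intact.

**16 to 15, then to 13 and 14.** The carboxylic acid is traced to its ethyl ester and the side-chain C=C bond is cut between two commercial two- and three-carbon partners. The demand is E selectivity in the olefination and a hydrolysis that spares the silyl ether.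

**12 to 11, then to 10.** The O7–Si bond is removed, then C3–O is replaced by C3–B and O7–H by O7–B. This traces both free hydroxyls to one boron atom. The forward oxidation must proceed with retention at C3, must be faster than cycloreversion, and must spare the silyl ketal.

**10 to 9.** The C2–C3 and C4–C5 bonds are cut in a retro-[4+2] step. Two rings and four stereocentres disappear, leaving a furan and an E alkene joined only through O7–B. The forward cycloaddition must be regioselective, endo in boron and selective for one furan face.

**9 to 8, then to 7 and 2.** The furan O–Si bond and then the O7–B bond are cut. Boron carries one alkyl spectator and not a second alkoxy group, so that the alkene stays an activated dienophile and alkoxy groups cannot scramble. The spectator is isopinocampheyl because it is the only stereogenic element that can choose the furan face, it comes from hydroboration, and it leaves in the oxidation that frees C3–OH. Triisopropylsilyl is chosen so that the bridgehead ketal survives three later steps. The assembly must be non-aqueous and run in one flask.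

**7 to 6, then to 4 and 5; 4 to 3.** One B–OEt bond is traded back for a B–C bond to a second terpene group, and the B–alkenyl bond is cut by retro-hydroboration. A crystalline dialkylborane adds only once to a terminal alkyne, which avoids the double addition that a monoalkylborane would give. The demand is removal of exactly one terpene group.

**2 to 1.** The C1–C7 bond is cut, leaving the parent butenolide and a one-carbon electrophile. The forward step must hydroxymethylate the α-carbon of an unsaturated lactone.

## Other disconnections considered

**Alternative 1:** The cut is at C4–isopropyl and C3–O on the flat dienone monoketal A1.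
- Forward key step: Cu(OTf)2 with a chiral phosphoramidite adds i-Pr2Zn to C4 of A1, and the zinc enolate is hydroxylated at C3 by an N-sulfonyloxaziridine anti to the new isopropyl group, giving A2.
- In favour: enantiocontrol is catalytic and rests on a known reaction class, which is better than the chosen plan on both counts. A1 is achiral and a few steps from a cheap phenol. C7 is present from the start.
- Against: secondary dialkylzinc reagents are slow and usually less selective donors, and zinc enolates are oxidised sluggishly. C5 is left at the ketone level. After ketal hydrolysis the ene-dione is a tautomer of a hydroquinone, C4 becomes enolisable, and the C5 carbonyl must be reduced in preference to C2 and cis to isopropyl.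
- Comparison: on mechanism and precedent it is the better plan. On structure it sets two of the three centres where the chosen plan sets all three together with the C2/C5 oxidation pattern. On step count it is about equal, because the saved early steps are spent on a delicate reduction.

**Alternative 2:** The cut is at C1–C2 and O–C7 of the carbocycle.
- Forward key step: the nitrile oxide from aldoxime A3 (NaOCl) adds to its own vinyl group and gives the cyclohexane-fused isoxazoline A4.
- In favour: intramolecular nitrile oxide cycloadditions are reliable and regiocontrolled by the tether, which is better than the chosen key step. N–O cleavage (Mo(CO)6) later reveals the C2 ketone and C7–OH together. The stereocentres are carried in, not created, so the absolute configuration is secure, which is at least equal to the chosen plan.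
- Against: A3 needs an acyclic stereotetrad C3–C6 with a branched centre between two oxygenated ones, which is many steps. After N–O cleavage the C1=C6 alkene must arise by loss of the C6 ether while the C7 hydroxyl, also β to the ketone, can leave instead. The isobutyrate must survive all of this, and O3 must change from silyl to acyl late.
- Comparison: mechanistically safer in the ring-forming step, clearly longer, and weaker in end-game chemoselectivity. The chosen plan obtains the enone with both oxygens placed directly from the cycloadduct.

**Alternative 3:** The cut is at C1–C6.
- Forward key step: catalytic Hg(OCOCF3)2 (divalent mercury) in aqueous acetone converts the C-isopropyl enopyranoside A5 by Ferrier carbocyclisation into the cyclohexanone A6.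
- In favour: the absolute configuration comes from the chiral pool, which is better than reliance on an untested auxiliary. The reaction is well established. O3 and O5 are differentiated as silyl and 4-methoxybenzyl ethers from the outset, which is at least equal to the ketal-based differentiation.
- Against: the isopropyl branch must be placed on the pyranose with inversion and cis to O2, which needs several protecting-group and activation steps. Mercury salts are used. A6 lacks C7, so dehydration to the enone and an α-hydroxymethylation of a hindered enone must follow.
- Comparison: better on certainty of configuration, worse on length (well above the chosen route), and C7 has to be added late instead of being present from the first step.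

Key step: step 5

Remark: the route is written for the α-pinene enantiomer whose isopinocampheyl group directs the dienophile to the furan face that leads to the natural configuration; the sense of this induction cannot be predicted reliably and both terpene antipodes are equally available.

## Route

Step 1
Reactants: 1 furan-2(5H)-one
Product: 2 3-(hydroxymethyl)furan-2(5H)-one
Conditions: 37% aq. HCHO (3 equiv), PBu3 (0.2 equiv), CHCl3/MeOH, rt
Reagents that add atoms: formaldehyde, C=O
Why: Morita–Baylis–Hillman reaction: the phosphine adds to C4 of the butenolide, the lactone enolate attacks formaldehyde through C3, and proton transfer with loss of the phosphine restores the alkene; excess formaldehyde should outrun Rauhut–Currier dimerisation, and no stereocentre is formed.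

Step 2
Reactants: 3 α-pinene (one enantiomer, selected for 10)
Product: 4 diisopinocampheylborane
Conditions: BH3·SMe2 (1 equiv), 3 (2.3 equiv), THF, 0 °C, 3 d; crystals collected under Ar
Reagents that add atoms: borane–dimethyl sulfide, C[S+](C)[BH3-]
Why: Hydroboration from the face anti to the gem-dimethyl bridge with boron at the less substituted carbon sets all stereocentres of both terpene groups; slow equilibration with a slight excess of 3 lets the stereochemically homogeneous dimer crystallise, which raises its enantiomeric purity above that of 3.

Step 3
Reactants: 4 diisopinocampheylborane; 5 3-methylbut-1-yne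
Product: 7 ethyl [(E)-3-methylbut-1-enyl](isopinocampheyl)borinate, via B-[(E)-3-methylbut-1-enyl]diisopinocampheylborane 6 (not isolated)
Conditions: 5 (1.1 equiv), THF, −25 → 0 °C; then CH3CHO (1.05 equiv), 0 °C; volatiles and α-pinene removed in vacuo
Reagents that add atoms: acetaldehyde, CC=O
Why: The hindered dialkylborane adds once, syn and anti-Markovnikov, to the terminal alkyne and sets the E alkene; one terpene group is then excised by β-hydride transfer to acetaldehyde (dehydroboration with carbonyl reduction), and the resulting borinate is much less Lewis acidic, so the second group should react far more slowly and one equivalent of aldehyde should stop at 7.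

Step 4
Reactants: 7 ethyl [(E)-3-methylbut-1-enyl](isopinocampheyl)borinate; 2 3-(hydroxymethyl)furan-2(5H)-one
Product: 9 [2-(triisopropylsilyloxy)furan-3-yl]methyl [(E)-3-methylbut-1-enyl](isopinocampheyl)borinate, via (2-oxo-2,5-dihydrofuran-3-yl)methyl [(E)-3-methylbut-1-enyl](isopinocampheyl)borinate 8 (not isolated)
Conditions: PhMe, rt, repeated evaporation (removal of EtOH); then TIPSOTf (1.1 equiv), Et3N (1.5 equiv), CH2Cl2, −78 → 0 °C; pentane, filtration under Ar; used at once
Reagents that add atoms: triisopropylsilyl trifluoromethanesulfonate, CC(C)[Si](OS(=O)(=O)C(F)(F)F)(C(C)C)C(C)C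
Why: Borinic esters exchange alkoxy groups readily and removal of volatile ethanol drives the transesterification to 8; soft enolisation with silyl triflate and amine then removes a C5 proton of the butenolide and silylates the carbonyl oxygen, helped by the gain in furan aromaticity, while the strong B–O bond should not be exchanged by the silyl triflate.

Step 5
Reactants: 9 [2-(triisopropylsilyloxy)furan-3-yl]methyl [(E)-3-methylbut-1-enyl](isopinocampheyl)borinate
Product: 10 tricyclic oxanorbornene–oxaborinane cycloadduct (B-isopinocampheyl; boron endo at C3; isopropyl exo at C4; triisopropylsilyloxy on bridgehead C2)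
Conditions: PhMe (0.01 M), BHT (cat.), 40 → 60 °C, Ar; solution used directly in step 6
Reagents that add atoms: none
Why: Proposed new method: a concerted, asynchronous thermal [4+2] cycloaddition in which the electron-rich 2-silyloxyfuran adds across its C2 and C5 to the alkenylborinate, whose alkene is lowered in LUMO energy by the vacant boron p orbital; the closest known reaction types are boron-tethered intramolecular Diels–Alder reactions of alkenylboronates with dienyl alcohols, silicon-tethered cycloadditions of vinylsilanes, and intermolecular cycloadditions of 2-silyloxyfurans with electron-poor alkenes. The three-atom C7–O7–B tether is anchored at the internal diene carbon C1, so the boron-bearing carbon can only reach the adjacent terminus C2 and the isopropyl-bearing carbon must bond to C5, the same sense that the polarisation of the partners (nucleophilic furan C5, electrophilic β-carbon of the alkenylborane) favours. Ring A, the oxanorbornene carbocycle, closes by suprafacial addition to both components; ring B, the six-membered oxaborinane, closes through the new C2–C3 bond as a ring fused along C1–C2, with the C1=C6 alkene exocyclic to it. C2 and C5 are held cis by the furan oxygen, and C3 and C4 are trans because the E alkene adds suprafacially. Boron is endo because an exo boron would need a nearly antiperiplanar B–C3–C2–C1 arrangement that a six-membered ring cannot span, and this places isopropyl exo. The absolute sense, that is the furan face attacked, rests on the isopinocampheyl group, whose methine hydrogen should eclipse one boron substituent so that its two unequal ring branches flank the boron plane and meet the dienophile side differently in the two diastereomeric transition states; this bias is untested and may be modest. The step also needs the cycloaddition to outpace dehydroboration of the terpene group and intermolecular reaction, which moderate temperature, high dilution and the entropic advantage of the tether should secure.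

Step 6
Reactants: 10 tricyclic oxanorbornene–oxaborinane cycloadduct
Product: 11 (1S,4S,5R,6R)-2-(hydroxymethyl)-5-exo-isopropyl-1-(triisopropylsilyloxy)-7-oxabicyclo[2.2.1]hept-2-en-6-endo-ol
Conditions: NaBO3·4H2O (5 equiv), THF/H2O, 0 °C → rt, added to the cooled solution from step 5; Et3N-deactivated silica
Reagents that add atoms: sodium perborate tetrahydrate, [Na+].[Na+].O[B-]1(O)OO[B-](O)(O)OO1
Why: Peroxoborate oxidises both B–C bonds by 1,2-migration from boron to oxygen with retention, so the endo C3–B bond becomes the endo C3–OH (trans to isopropyl) and hydrolysis of the borate frees O7; the mildly basic medium should leave the base-stable silyl ketal intact and the low temperature limits cycloreversion.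

Step 7
Reactants: 11 the oxanorbornene diol
Product: 12 (1S,4S,5R,6R)-2-[(tert-butyldimethylsilyloxy)methyl]-5-exo-isopropyl-1-(triisopropylsilyloxy)-7-oxabicyclo[2.2.1]hept-2-en-6-endo-ol
Conditions: TBSCl (1.05 equiv), imidazole, CH2Cl2, 0 °C
Reagents that add atoms: tert-butyldimethylsilyl chloride, CC(C)(C)[Si](C)(C)Cl
Why: Silylation discriminates the unhindered primary allylic hydroxyl from the endo secondary hydroxyl, which is flanked by the bridgehead silyl ketal and the isopropyl-bearing carbon.

Step 8
Reactants: 13 (tert-butyldimethylsilyloxy)acetaldehyde; 14 ethyl 2-(triphenylphosphoranylidene)propanoate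
Product: 15 ethyl (E)-4-(tert-butyldimethylsilyloxy)-2-methylbut-2-enoate
Conditions: CH2Cl2, rt
Reagents that add atoms: none
Why: Wittig reaction of a stabilised α-methyl ylide; reversible oxaphosphetane formation places the ester trans to the silyloxymethyl group and gives the E trisubstituted alkene of the side chain.

Step 9
Reactants: 15 ethyl (E)-4-(tert-butyldimethylsilyloxy)-2-methylbut-2-enoate
Product: 16 (E)-4-(tert-butyldimethylsilyloxy)-2-methylbut-2-enoic acid
Conditions: LiOH·H2O, THF/MeOH/H2O, 0 °C → rt; cold 1 M HCl to pH 4
Reagents that add atoms: lithium hydroxide monohydrate, [Li+].[OH-].O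
Why: Saponification of the ethyl ester; the primary silyl ether should tolerate cold aqueous hydroxide and brief acidification to pH 4, and the conjugated E alkene is not at risk.

Step 10
Reactants: 12 the mono-silylated oxanorbornenol; 16 (E)-4-(tert-butyldimethylsilyloxy)-2-methylbut-2-enoic acid
Product: 17 (1S,4S,5S,6R)-2-[(tert-butyldimethylsilyloxy)methyl]-5-exo-isopropyl-1-(triisopropylsilyloxy)-7-oxabicyclo[2.2.1]hept-2-en-6-endo-yl (E)-4-(tert-butyldimethylsilyloxy)-2-methylbut-2-enoate
Conditions: 16, 2,4,6-trichlorobenzoyl chloride, Et3N, PhMe, rt; then 12, DMAP, rt → 40 °C
Reagents that add atoms: none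
Why: Yamaguchi esterification: DMAP attacks the less hindered acyl group of the mixed anhydride and the acylpyridinium acylates the hindered endo C3–OH; the medium stays basic, so the silyl ketal keeps O5 masked and the acyl group can only go to O3, and no stereocentre is touched.

Step 11
Reactants: 17 the C3 ester with intact silyl ketal
Product: 18 (1R,5S,6S)-3-[(tert-butyldimethylsilyloxy)methyl]-5-hydroxy-6-isopropyl-2-oxocyclohex-3-en-1-yl (E)-4-(tert-butyldimethylsilyloxy)-2-methylbut-2-enoate
Conditions: PPTS (0.2 equiv), THF/H2O 10:1, 0 °C → rt
Reagents that add atoms: none
Why: Acid-catalysed ketal hydrolysis: protonation of the bridging oxygen and strain-releasing C2–O cleavage give a silyloxy-stabilised allyl cation that loses silicon to water, unveiling the C2 enone and the C5 hydroxyl with C5 unchanged because its C–O bond is not broken; ionisation of a strained ketal should be far faster than acid cleavage of primary silyl ethers, and the trans 1,3-relationship of O3 and O5 disfavours acyl migration.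

Step 12
Reactants: 18 the hydroxy enone
Product: 19 (1R,5S,6S)-3-[(tert-butyldimethylsilyloxy)methyl]-5-(isobutyryloxy)-6-isopropyl-2-oxocyclohex-3-en-1-yl (E)-4-(tert-butyldimethylsilyloxy)-2-methylbut-2-enoate
Conditions: (i-PrCO)2O, pyridine, DMAP (cat.), CH2Cl2, 0 °C → rt
Reagents that add atoms: isobutyric anhydride, CC(C)C(=O)OC(=O)C(C)C
Why: DMAP-catalysed acylation of the only free hydroxyl; pyridine is too weak a base to enolise the α-acyloxy ketone, and the C3 configuration (ester trans to isopropyl) is in any case the more stable one.

Step 13
Reactants: 19 the bis-silyl ether diester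
Product: 20 CNP0254776.1, (1R,5S,6S)-3-(hydroxymethyl)-5-(isobutyryloxy)-6-isopropyl-2-oxocyclohex-3-en-1-yl (E)-4-hydroxy-2-methylbut-2-enoate
Conditions: HF·pyridine, pyridine/THF, 0 °C → rt
Reagents that add atoms: none
Why: Fluoride cleaves both primary silyl ethers under buffered, slightly acidic conditions in which neither ester should migrate nor C3 epimerise; the freed hydroxyls are remote from both acyl groups (C7 is trans to C5 across the C1=C6 alkene).

## Compound list

1 | furan-2(5H)-one | O=C1OCC=C1 | starting material
2 | 3-(hydroxymethyl)furan-2(5H)-one | O=C1OCC=C1CO | intermediate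
3 | α-pinene (the structures do not show the hand of the terpene, free or on boron) | CC1=CCC2CC1C2(C)C | starting material
4 | diisopinocampheylborane | [BH](C1CC2CC(C1C)C2(C)C)C1CC2CC(C1C)C2(C)C | intermediate
5 | 3-methylbut-1-yne | CC(C)C#C | starting material
6 | B-[(E)-3-methylbut-1-enyl]diisopinocampheylborane | B(C1CC2CC(C1C)C2(C)C)(C1CC2CC(C1C)C2(C)C)/C=C/C(C)C | intermediate
7 | ethyl [(E)-3-methylbut-1-enyl](isopinocampheyl)borinate | CCOB(C1CC2CC(C1C)C2(C)C)/C=C/C(C)C | intermediate
8 | (2-oxo-2,5-dihydrofuran-3-yl)methyl [(E)-3-methylbut-1-enyl](isopinocampheyl)borinate | B(C1CC2CC(C1C)C2(C)C)(OCC1=CCOC1=O)/C=C/C(C)C | intermediate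
9 | [2-(triisopropylsilyloxy)furan-3-yl]methyl [(E)-3-methylbut-1-enyl](isopinocampheyl)borinate | B(C1CC2CC(C1C)C2(C)C)(OCc1ccoc1O[Si](C(C)C)(C(C)C)C(C)C)/C=C/C(C)C | intermediate
10 | tricyclic oxanorbornene–oxaborinane cycloadduct (boron endo at C3, isopropyl exo at C4, silyl ketal at bridgehead C2) | B1(C2CC3CC(C2C)C3(C)C)OCC4=C[C@@H]5O[C@@]4(O[Si](C(C)C)(C(C)C)C(C)C)[C@H]1[C@H]5C(C)C | intermediate
11 | (1S,4S,5R,6R)-2-(hydroxymethyl)-5-exo-isopropyl-1-(triisopropylsilyloxy)-7-oxabicyclo[2.2.1]hept-2-en-6-endo-ol | OCC1=C[C@@H]2O[C@@]1(O[Si](C(C)C)(C(C)C)C(C)C)[C@H](O)[C@H]2C(C)C | intermediate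
12 | (1S,4S,5R,6R)-2-[(tert-butyldimethylsilyloxy)methyl]-5-exo-isopropyl-1-(triisopropylsilyloxy)-7-oxabicyclo[2.2.1]hept-2-en-6-endo-ol | CC(C)(C)[Si](C)(C)OCC1=C[C@@H]2O[C@@]1(O[Si](C(C)C)(C(C)C)C(C)C)[C@H](O)[C@H]2C(C)C | intermediate
13 | (tert-butyldimethylsilyloxy)acetaldehyde | CC(C)(C)[Si](C)(C)OCC=O | starting material
14 | ethyl 2-(triphenylphosphoranylidene)propanoate | CCOC(=O)C(C)=P(c1ccccc1)(c1ccccc1)c1ccccc1 | starting material
15 | ethyl (E)-4-(tert-butyldimethylsilyloxy)-2-methylbut-2-enoate | CCOC(=O)/C(C)=C/CO[Si](C)(C)C(C)(C)C | intermediate
16 | (E)-4-(tert-butyldimethylsilyloxy)-2-methylbut-2-enoic acid | OC(=O)/C(C)=C/CO[Si](C)(C)C(C)(C)C | intermediate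
17 | 6-endo ester of 12 with 16 (silyl ketal intact) | CC(C)(C)[Si](C)(C)OCC1=C[C@@H]2O[C@@]1(O[Si](C(C)C)(C(C)C)C(C)C)[C@H](OC(=O)/C(C)=C/CO[Si](C)(C)C(C)(C)C)[C@H]2C(C)C | intermediate
18 | (1R,5S,6S)-3-[(tert-butyldimethylsilyloxy)methyl]-5-hydroxy-6-isopropyl-2-oxocyclohex-3-en-1-yl (E)-4-(tert-butyldimethylsilyloxy)-2-methylbut-2-enoate | C/C(=C\CO[Si](C)(C)C(C)(C)C)C(=O)O[C@H]1C(=O)C(CO[Si](C)(C)C(C)(C)C)=C[C@H](O)[C@@H]1C(C)C | intermediate
19 | 5-O-isobutyrate of 18 | C/C(=C\CO[Si](C)(C)C(C)(C)C)C(=O)O[C@H]1C(=O)C(CO[Si](C)(C)C(C)(C)C)=C[C@H](OC(=O)C(C)C)[C@@H]1C(C)C | intermediate
20 | CNP0254776.1, (1R,5S,6S)-3-(hydroxymethyl)-5-(isobutyryloxy)-6-isopropyl-2-oxocyclohex-3-en-1-yl (E)-4-hydroxy-2-methylbut-2-enoate | C/C(=C\CO)C(=O)O[C@H]1C(=O)C(CO)=C[C@H](OC(=O)C(C)C)[C@@H]1C(C)C | target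

## Step count and least certain steps

Total: 13 steps. Longest linear sequence: 10 steps (steps 2, 3, 4, 5, 6, 7, 10, 11, 12, 13, from 3 to 20).

**Step 5 (key step, new method).**
- Most likely problem: poor facial selectivity, because the chiral group sits on a trigonal boron that points away from the furan.
- Other risks: dehydroboration of the terpene group on warming; Lewis-acid-assisted anti elimination of the C3–B bond across the C2–O bridge bond, which lies nearly antiperiplanar to it.
- Fallback on known chemistry, setting out from 2 and 5 and returning at 11:
  - Hydrosilylation of 5 with HSiMe2Cl under Pt2[(CH2=CHSiMe2)2O]3 (zerovalent platinum) should give (E)-chloro(dimethyl)(3-methylbut-1-enyl)silane F1.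
  - F1 silylates 2 (Et3N, DMAP) to the silyl ether F2, and TIPSOTf/Et3N gives the silyloxyfuran F3.
  - A thermal silicon-tethered intramolecular Diels–Alder reaction (PhMe, sealed tube, 110–150 °C) should give the racemic oxanorbornene–oxasilinane F4.
  - Tamao–Fleming oxidation (H2O2, KF, KHCO3, THF/MeOH) with retention gives racemic 11, and the antipode of 11, F5, is removed by preparative chromatography on a chiral stationary phase.

**Step 4.**
- Most likely problem: incomplete transesterification, or loss of the B–O link during soft enolisation, so that free or O-silylated alcohol is carried into the cycloaddition without a tether.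
- Fallback, setting out from 2 and 7 and returning at 9, forms the B–O bond last:
  - 2 is silylated with Me3SiCl/Et3N to 3-[(trimethylsilyloxy)methyl]furan-2(5H)-one F7 and enolised with TIPSOTf/Et3N to the bis-silyl furan F8.
  - 7 is converted with BCl3 into chloro[(E)-3-methylbut-1-enyl](isopinocampheyl)borane F6.
  - B–Cl/Si–O exchange between F6 and F8 at low temperature gives 9 with loss of Me3SiCl.

**Step 6.**
- Most likely problem: slow oxidation of two hindered B–C bonds, which leaves time for cycloreversion, elimination across C2–C3, or collapse of the silyl ketal in the aqueous base.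
- Fallback, setting out from 10 and returning at 11: the terpene group is first excised with excess acetaldehyde to give the cyclic ethyl boronate F9, which needs only one B–C oxidation and can be purified. F9 is then oxidised under neutral, anhydrous conditions with Me3NO in THF to 11.

**Step 10.**
- Most likely problem: failure to acylate the crowded endo hydroxyl with an α-branched, conjugated acyl donor, or deconjugation of the activated acid.
- Fallback, setting out from 12 and returning at 17: 12 is acylated with the small 2-(diethoxyphosphoryl)propanoic acid (DCC, DMAP) to the phosphonate ester F10. A Horner–Wadsworth–Emmons reaction of F10 with 13 (LiCl, DBU, MeCN) then builds the E alkene on the ester already in place.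

**Step 1.**
- Most likely problem: sluggish addition of the phosphine to the lactone, and competing dimerisation of the butenolide.
- Fallback, setting out from 1 and returning at 2: bromine addition gives trans-3,4-dibromodihydrofuran-2(3H)-one F11, Et3N eliminates HBr to 3-bromofuran-2(5H)-one F12, and a Stille coupling with Bu3SnCH2OH under Pd(PPh3)4 (zerovalent palladium) installs the hydroxymethyl group.

## Further compounds

F1 | step 5 | (E)-chloro(dimethyl)(3-methylbut-1-enyl)silane | C[Si](C)(Cl)/C=C/C(C)C
F2 | step 5 | 3-({dimethyl[(E)-3-methylbut-1-enyl]silyl}oxymethyl)furan-2(5H)-one | C[Si](C)(OCC1=CCOC1=O)/C=C/C(C)C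
F3 | step 5 | dimethyl[(E)-3-methylbut-1-enyl]{[2-(triisopropylsilyloxy)furan-3-yl]methoxy}silane | C[Si](C)(OCc1ccoc1O[Si](C(C)C)(C(C)C)C(C)C)/C=C/C(C)C
F4 | step 5 | racemic oxanorbornene–oxasilinane cycloadduct (silicon endo at C3, isopropyl exo at C4; one enantiomer drawn) | C[Si]1(C)OCC2=C[C@@H]3O[C@@]2(O[Si](C(C)C)(C(C)C)C(C)C)[C@H]1[C@H]3C(C)C
F5 | step 5 | antipode of 11 | OCC1=C[C@H]2O[C@]1(O[Si](C(C)C)(C(C)C)C(C)C)[C@@H](O)[C@@H]2C(C)C
F6 | step 4 | chloro[(E)-3-methylbut-1-enyl](isopinocampheyl)borane | ClB(C1CC2CC(C1C)C2(C)C)/C=C/C(C)C
F7 | step 4 | 3-[(trimethylsilyloxy)methyl]furan-2(5H)-one | C[Si](C)(C)OCC1=CCOC1=O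
F8 | step 4 | triisopropyl({3-[(trimethylsilyloxy)methyl]furan-2-yl}oxy)silane | C[Si](C)(C)OCc1ccoc1O[Si](C(C)C)(C(C)C)C(C)C
F9 | step 6 | cyclic ethyl boronate of the cycloadduct (B-ethoxy oxaborinane) | CCOB1OCC2=C[C@@H]3O[C@@]2(O[Si](C(C)C)(C(C)C)C(C)C)[C@H]1[C@H]3C(C)C
F10 | step 10 | 6-endo 2-(diethoxyphosphoryl)propanoate of 12 (epimers at the phosphonate carbon) | CC(C)(C)[Si](C)(C)OCC1=C[C@@H]2O[C@@]1(O[Si](C(C)C)(C(C)C)C(C)C)[C@H](OC(=O)C(C)P(=O)(OCC)OCC)[C@H]2C(C)C
F11 | step 1 | trans-3,4-dibromodihydrofuran-2(3H)-one (racemic; one enantiomer drawn) | Br[C@H]1COC(=O)[C@@H]1Br
F12 | step 1 | 3-bromofuran-2(5H)-one | BrC1=CCOC1=O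
A1 | alternative 1 | 2-[(tert-butyldimethylsilyloxy)methyl]-4,4-dimethoxycyclohexa-2,5-dien-1-one | O=C1C=CC(OC)(OC)C=C1CO[Si](C)(C)C(C)(C)C
A2 | alternative 1 | (5R,6R)-2-[(tert-butyldimethylsilyloxy)methyl]-6-hydroxy-5-isopropyl-4,4-dimethoxycyclohex-2-en-1-one | O[C@H]1C(=O)C(CO[Si](C)(C)C(C)(C)C)=CC(OC)(OC)[C@@H]1C(C)C
A3 | alternative 2 | acyclic aldoxime with O3 silyl ether, C4 isopropyl, O5 isobutyrate, C6 methoxymethyl ether and terminal vinyl group | ON=C[C@H](O[Si](C)(C)C(C)(C)C)[C@@H](C(C)C)[C@@H](OC(=O)C(C)C)[C@H](OCOC)C=C
A4 | alternative 2 | cyclohexane-fused isoxazoline (C1 epimers) | CC(C)(C)[Si](C)(C)O[C@H]1C2=NOCC2[C@@H](OCOC)[C@H](OC(=O)C(C)C)[C@@H]1C(C)C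
A5 | alternative 3 | methyl 3,6-dideoxy-3-C-isopropyl-2-O-(4-methoxybenzyl)-4-O-(tert-butyldimethylsilyl)hex-5-enopyranoside (O2 cis and O4 trans to isopropyl) | COC1OC(=C)[C@H](O[Si](C)(C)C(C)(C)C)[C@@H](C(C)C)[C@H]1OCc2ccc(OC)cc2
A6 | alternative 3 | 2-(tert-butyldimethylsilyloxy)-5-hydroxy-3-isopropyl-4-(4-methoxybenzyloxy)cyclohexan-1-one | CC(C)(C)[Si](C)(C)O[C@H]1C(=O)CC(O)[C@H](OCc2ccc(OC)cc2)[C@@H]1C(C)C
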